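At the early reading of 6.00 h the beta flask already holds 65.0% of target, and from 12.0 h on it stays near 71.1% within the scatter, so what must be reckoned is chiefly the end state, and after it how fast that state is reached.

| flask | substrate | first nucleophile | second nucleophile | temperature | remark | time |
|---|---|---|---|---|---|---|
| beta | 10 mM | 12 mM | 25 mM | 25 °C | run made earlier |  |
| west | 10 mM | 8.00 mM | 25.0 mM | 25 °C |  | 5.0 d |
| north-east | 10 mM | 8.00 mM | 25.0 mM | 5 °C |  | 5.0 d |
| north | 10 mM | 8.00 mM | 25.0 mM |  | at 25 °C until 25 h, from then on at 5 °C | 5.0 d |

beta run (percent of the substrate charged): time / h: target / % = 6.00: 65.0; 12.0: 71.1; 20.0: 71.1; 25.0: 70.7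

(readings scatter by 0.5 percentage points)

- percent here means substrate units held: one side product counts as two
- the numbers in the tables scatter by 0.5 percentage points (one standard deviation)
- steps thought possible: substrate + intermediate -> side product; substrate -> intermediate; first nucleophile + intermediate -> target; second nucleophile + intermediate -> other capture product
- the earlier runs do not show what temperature does; that part of a forecast is a guess

* which flask leads in amount of target, in percent of the substrate charged ("all alike" within 1.5 percentage points) (west / north-east / north / all alike)
* how much target is there at the end, in percent of the substrate charged: west
* how much target is there at the end, in percent of the substrate charged: north-east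
* how much target is there at the end, in percent of the substrate charged: north

If the gap between target and its plateau in the beta flask closes at first order, the reading at 6.00 h gives

k = ln(71.1% / 6.1 percentage points) / 6.00 h = 0.409 h⁻¹

This is a half-life of 1.69 h. The change of temperature in north at 25 h comes far later than that, with hardly any substrate reckoned to remain, so north is reckoned as west.

The end state is reckoned here from how the intermediate divides. Its two captures grow as k(first)[first nucleophile] against k(second)[second nucleophile], and integrating this gives a ratio of logarithms of start over end concentrations. Counting the whole shortfall in beta as other capture product, and setting side product aside as an assumption of this reckoning: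

ln(12 mM / 4.89 mM) / ln(25 mM / 22.1 mM) = 7.31

This number is the capture ratio, the selectivity factor of first over second nucleophile. For west, a trial amount of target leaves the rest of the substrate as other capture product. That gives [second nucleophile], the capture ratio then returns a new target, and the mean of trial and return is the next trial:

7.11 mM → 5.93 mM → 5.87 mM, that is 58.7% in west and north.

Carrying the capture ratio unchanged to 5 °C gives the same figure for north-east, but that is a guess.

The forecast says all alike, with 58% for west, 58% for north-east and 58% for north, a little below this reckoning, and of the cold flask it says: “At 5 °C, activation may be about ten times slower, but 5 days still nearly completes it.”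

The flasks give 58.6% in west, 65.0% in north-east and 58.6% in north, so north-east leads.

    substrate + intermediate → side product (k = 6.44 M⁻¹ h⁻¹, Ea = 68.0 kJ mol⁻¹)
    substrate → intermediate (k = 0.459 h⁻¹, Ea = 99.0 kJ mol⁻¹)
    first nucleophile + intermediate → target (k = 167 M⁻¹ h⁻¹, Ea = 53.0 kJ mol⁻¹)
    second nucleophile + intermediate → other capture product (k = 21.0 M⁻¹ h⁻¹, Ea = 75.0 kJ mol⁻¹)
    (constants at 25 °C)

The reckoning and the flasks part at north-east, where 18.8% of the first and 89.5% of the second nucleophile remain at 5.00 d, and the same ratio of logarithms reads 15.1, twice the capture ratio reckoned from beta. A neighbour of north charged with 4.0 mM of substrate takes the beta capture ratio through the same passes: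

2.84 mM → 2.59 mM → 2.68 mM, that is 67.0%.

That flask holds 67.4% of target.

The earlier runs and the new flask stem from a simulated flask from invented constants.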